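**Plan**

- Retrosynthesis: remove the C16 formate, then cut C8=C17 (the formyl carbon; one-carbon Wittig on a 6,7-epoxy-8-ketone, which unravels to 6-OH/C7=C8/CHO). Ring A is cut at C2–C3 and C4–C5 into isobutylene and a ring-B dienol ether carrying a 2-iodoethyl arm on C10. The side chain is cut at C13=C14 (Wittig) and C9–C11 (Michael), and C10–C20 by conjugate addition.
- Forward: ring B comes from 3-ethoxycyclohexenone. The C10 quaternary centre is made first, then the side chain, then the iodoethyl arm and the C6=C7 bond. Ring A is then closed by annulation with isobutylene, and the C6/C7/C8/C17 oxidation pattern is developed from the enone.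
- Enabling feature: C5 is the γ-carbon of a ring-B cyclohex-2-enone (C8=O, C7=C6). As the silyl dienol ether it is a vinylogous nucleophile that sits exactly one six-membered ring from C2 of the arm on C10 once C3–C4 is inserted. C4 is a gem-dimethyl carbon, i.e. the tertiary radical/cation that isobutylene gives.
- Stereochemistry: C10 by catalyst-controlled conjugate addition. C5 (trans fusion) and C9 (equatorial chain) by equilibration through the C8 enone. C6 by epoxidation anti to C20. C13=C14 by Wittig reaction of an α-silyloxy ketone.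

Key step: step 11

Remark: labdane numbering is used in the text (C1–C10 decalin, C11–C16 side chain, C17 formyl carbon, C18/C19 on C4, C20 on C10); "H-5 face" and "C20 face" name the two decalin faces of the target (H-5, H-9 and 6-OH on the first; C20 and the C9 chain on the second); TBS = tert-butyldimethylsilyl.

**Route**

Step 1
Reactants: 1 3-ethoxycyclohex-2-en-1-one
Product: 3 3-vinylcyclohex-2-en-1-one, via 3-ethoxy-1-vinylcyclohex-2-en-1-ol 2 (not isolated)
Conditions: CH2=CHMgBr, THF, 0 °C; then 1 M HCl, 0 °C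
Reagents that add atoms: vinylmagnesium bromide, C=C[Mg]Br
Why: Stork–Danheiser sequence; 1,2-addition to the vinylogous ester followed by acid hydrolysis and loss of ethanol transposes the carbonyl and gives the 3-substituted enone.

Step 2
Reactants: 3 3-vinylcyclohex-2-en-1-one
Product: 5 (S)-trimethyl[(3-methyl-3-vinylcyclohex-1-en-1-yl)oxy]silane, via bromomagnesium enolate 4 (not isolated)
Conditions: MeMgBr, Cu(OTf)2 (4 mol%), chiral NHC ligand (as imidazolinium salt, 5 mol%), Et2O, −30 °C; then Me3SiCl, Et3N, DMPU, −30 → 0 °C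
Reagents that add atoms: methylmagnesium bromide, C[Mg]Br; chlorotrimethylsilane, C[Si](C)(C)Cl
Why: copper-catalysed enantioselective conjugate addition of a Grignard reagent, which with NHC–copper catalysts adds 1,4 rather than 1,6 to 3-alkenylcyclohexenones; the ligand enantiomer is chosen to give the (S) quaternary centre (C10), and silylation fixes the enolate toward C9.

Step 3
Reactants: 6 (tert-butyldimethylsilyloxy)acetaldehyde
Product: 7 1-(tert-butyldimethylsilyloxy)but-3-en-2-ol (racemic)
Conditions: CH2=CHMgBr, THF, −78 °C; then H2O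
Reagents that add atoms: vinylmagnesium bromide, C=C[Mg]Br
Why: Grignard addition to an aldehyde; the carbinol centre is oxidised in the next step.

Step 4
Reactants: 7 1-(tert-butyldimethylsilyloxy)but-3-en-2-ol
Product: 8 1-(tert-butyldimethylsilyloxy)but-3-en-2-one
Conditions: Dess–Martin periodinane, CH2Cl2, 0 °C → rt
Reagents that add atoms: none
Why: Dess–Martin oxidation of a secondary allylic alcohol to the vinyl ketone under neutral conditions that spare the silyl ether.

Step 5
Reactants: 5 (S)-trimethyl[(3-methyl-3-vinylcyclohex-1-en-1-yl)oxy]silane; 8 1-(tert-butyldimethylsilyloxy)but-3-en-2-one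
Product: 9 (3S)-2-[4-(tert-butyldimethylsilyloxy)-3-oxobutyl]-3-methyl-3-vinylcyclohexan-1-one (both epimers at C9)
Conditions: Sc(OTf)3 (10 mol%), i-PrOH (1.2 equiv), CH2Cl2, −78 → −40 °C
Reagents that add atoms: none
Why: Mukaiyama–Michael addition of the regiodefined enol silane to a vinyl ketone forms C9–C11; C9 is not controlled here and is set in step 12.

Step 6
Reactants: 9 (3S)-2-[4-(tert-butyldimethylsilyloxy)-3-oxobutyl]-3-methyl-3-vinylcyclohexan-1-one
Product: 10 methyl (2E)-3-[(tert-butyldimethylsilyloxy)methyl]-5-[(2S)-2-methyl-6-oxo-2-vinylcyclohexyl]pent-2-enoate (C9 epimers)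
Conditions: Ph3P=CHCO2Me, toluene, 90 °C
Reagents that add atoms: methyl (triphenylphosphoranylidene)acetate, COC(=O)C=P(c1ccccc1)(c1ccccc1)c1ccccc1
Why: Wittig reaction of a stabilised ylide, which should react only at the unhindered α-silyloxy ketone and place the ester trans to the CH2O group (the required E geometry), leaving the hindered ring ketone untouched.

Step 7
Reactants: 10 methyl (2E)-3-[(tert-butyldimethylsilyloxy)methyl]-5-[(2S)-2-methyl-6-oxo-2-vinylcyclohexyl]pent-2-enoate
Product: 11 methyl (2E)-3-[(tert-butyldimethylsilyloxy)methyl]-5-[(2S)-2-(2-hydroxyethyl)-2-methyl-6-oxocyclohexyl]pent-2-enoate (C9 epimers)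
Conditions: 9-BBN, THF, 0 °C → rt; then 30% H2O2, aq. NaOAc, 0 °C
Reagents that add atoms: hydrogen peroxide, OO
Why: anti-Markovnikov hydroboration–oxidation; 9-BBN should select the terminal vinyl group over the electron-poor trisubstituted enoate and the hindered ketone.

Step 8
Reactants: 11 methyl (2E)-3-[(tert-butyldimethylsilyloxy)methyl]-5-[(2S)-2-(2-hydroxyethyl)-2-methyl-6-oxocyclohexyl]pent-2-enoate
Product: 13 methyl (2E)-3-[(tert-butyldimethylsilyloxy)methyl]-5-[(6S)-6-(2-hydroxyethyl)-6-methyl-2-oxocyclohex-3-en-1-yl]pent-2-enoate (C9 epimers), via bis(trimethylsilyl) intermediate 12 (not isolated)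
Conditions: LiN(i-Pr)2 (2.2 equiv), Me3SiCl, THF, −78 °C; Pd(OAc)2, MeCN, rt; then 1 M HCl, THF, 0 °C
Reagents that add atoms: none
Why: Saegusa–Ito oxidation; kinetic deprotonation occurs at the C7 methylene rather than the hindered C9 methine, and divalent palladium dehydrogenates the enol silane to the C6=C7 enone, the O-silyl ether being cleaved on work-up.

Step 9
Reactants: 13 methyl (2E)-3-[(tert-butyldimethylsilyloxy)methyl]-5-[(6S)-6-(2-hydroxyethyl)-6-methyl-2-oxocyclohex-3-en-1-yl]pent-2-enoate
Product: 14 methyl (2E)-3-[(tert-butyldimethylsilyloxy)methyl]-5-[(6S)-6-(2-iodoethyl)-6-methyl-2-oxocyclohex-3-en-1-yl]pent-2-enoate (C9 epimers)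
Conditions: I2, PPh3, imidazole, CH2Cl2, 0 °C; aq. NaHCO3 work-up
Reagents that add atoms: iodine, II
Why: Appel-type iodination of the primary alcohol; it is done after step 8 so that no enolate ever meets the iodide.

Step 10
Reactants: 14 methyl (2E)-3-[(tert-butyldimethylsilyloxy)methyl]-5-[(6S)-6-(2-iodoethyl)-6-methyl-2-oxocyclohex-3-en-1-yl]pent-2-enoate
Product: 15 methyl (2E)-3-[(tert-butyldimethylsilyloxy)methyl]-5-[(6R)-2-(tert-butyldimethylsilyloxy)-6-(2-iodoethyl)-6-methylcyclohexa-2,4-dien-1-yl]pent-2-enoate (C9 epimers)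
Conditions: t-BuMe2SiOTf, Et3N, CH2Cl2, 0 °C → rt; aq. NaHCO3 work-up
Reagents that add atoms: tert-butyldimethylsilyl trifluoromethanesulfonate, CC(C)(C)[Si](C)(C)OS(=O)(=O)C(F)(F)F
Why: soft enolisation under equilibrating conditions should remove the γ-hydrogen at C5 and give the through-conjugated dienol ether (C8(OTBS)=C7–C6=C5), because the cross-conjugated isomer would need a strained tetrasubstituted C8=C9 enol ether next to the quaternary C10.

Step 11
Reactants: 15 methyl (2E)-3-[(tert-butyldimethylsilyloxy)methyl]-5-[(6R)-2-(tert-butyldimethylsilyloxy)-6-(2-iodoethyl)-6-methylcyclohexa-2,4-dien-1-yl]pent-2-enoate; 16 2-methylpropene (isobutylene)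
Product: 17 methyl (2E)-3-[(tert-butyldimethylsilyloxy)methyl]-5-[(8aR)-5,5,8a-trimethyl-2-oxo-1,2,4a,5,6,7,8,8a-octahydronaphthalen-1-yl]pent-2-enoate (mixture at C5 and C9)
Conditions: isobutylene (about 30 equiv, condensed), fac-Ir(ppy)3 (2 mol%), 2,6-lutidine, MeCN–CH2Cl2, blue LEDs, sealed tube, 20 °C; aq. NaHCO3 work-up
Reagents that add atoms: none
Why: Proposed new method: the photoexcited trivalent iridium complex transfers an electron to the C2–I bond of 15, the primary C2 radical adds to the CH2 terminus of isobutylene (C2–C3 bond) to give the tertiary C4 radical, this is oxidised by the tetravalent iridium complex to the tertiary cation (or cyclises first and is oxidised afterwards) and is captured by C5, the γ-terminus of the silyl dienol ether (C4–C5 bond), and loss of the silyl group to iodide returns the C8 enone. The closest known reaction types are photoredox radical–polar crossover carbofunctionalisation of alkenes with alkyl halides and cation–olefin cyclisation terminated by a silyl enol ether (vinylogous Mukaiyama/Reetz tert-alkylation), here merged into one [4+2] annulation. Ring A closes in a 6-exo mode with respect to the C5=C6 bond, and attack at the α-carbon C7 would need an eight-membered ring, so ring size enforces γ-regiochemistry. The only new stereocentre, C5, is not reliably controlled (the tether on C10 reaches C5 from its own face, so the cis-fused isomer should predominate) and is set afterwards in step 12, while C4 bears two methyl groups and is not stereogenic. The step needs the C2 radical to add intermolecularly before it does anything else, which the large excess of alkene secures together with the fact that its own ring closures onto C5/C6 would be disfavoured 4-exo or 5-endo modes; Markovnikov regiochemistry follows from attack at the unsubstituted alkene carbon.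

Step 12
Reactants: 17 methyl (2E)-3-[(tert-butyldimethylsilyloxy)methyl]-5-[(8aR)-5,5,8a-trimethyl-2-oxo-1,2,4a,5,6,7,8,8a-octahydronaphthalen-1-yl]pent-2-enoate
Product: 18 methyl (2E)-3-[(tert-butyldimethylsilyloxy)methyl]-5-[(1S,4aR,8aR)-5,5,8a-trimethyl-2-oxo-1,2,4a,5,6,7,8,8a-octahydronaphthalen-1-yl]pent-2-enoate (trans-fused, H-5 anti to C20; C9 chain equatorial, syn to C20)
Conditions: DBU (0.3 equiv), toluene, 80 °C
Reagents that add atoms: none
Why: base-mediated equilibration through the α′-enolate (C9) and the extended dienolate (C5) should favour the trans-fused decalin with the C9 chain equatorial, since the cis-fused isomers add an axial ring bond or extra gauche interactions without relieving the C4/C10 diaxial methyl contact.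

Step 13
Reactants: 18 methyl (2E)-3-[(tert-butyldimethylsilyloxy)methyl]-5-[(1S,4aR,8aR)-5,5,8a-trimethyl-2-oxo-1,2,4a,5,6,7,8,8a-octahydronaphthalen-1-yl]pent-2-enoate
Product: 19 the 6,7-epoxy-8-ketone derived from 18, epoxide on the H-5 face
Conditions: t-BuOOH, DBU, CH2Cl2, 0 °C → rt
Reagents that add atoms: tert-butyl hydroperoxide, CC(C)(C)OO
Why: Weitz–Scheffer nucleophilic epoxidation of the enone; the peroxide attacks C6 from the H-5 face because the C20 face is screened by the axial C20 and axial C4 methyl groups, which sets the C6–O configuration, and the β,β-disubstituted enoate is far less electrophilic.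

Step 14
Reactants: 19 the 6,7-epoxy-8-ketone
Product: 20 the C8 methoxymethylene enol ether of 19 (E/Z mixture at C8=C17)
Conditions: MeOCH2PPh3Cl, KN(SiMe3)2, THF, 0 °C; then 19, −78 → 0 °C
Reagents that add atoms: (methoxymethyl)triphenylphosphonium chloride, COC[P+](c1ccccc1)(c1ccccc1)c1ccccc1.[Cl-]
Why: Wittig one-carbon homologation of the ketone installs C17 at the aldehyde oxidation level; the enol ether geometry is irrelevant.

Step 15
Reactants: 20 the C8 methoxymethylene enol ether
Product: 22 methyl (2E)-5-[(1S,4R,4aR,8aS)-2-formyl-4-hydroxy-5,5,8a-trimethyl-1,4,4a,5,6,7,8,8a-octahydronaphthalen-1-yl]-3-(hydroxymethyl)pent-2-enoate, via silyl-protected hydroxy enal 21 (not isolated)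
Conditions: 1 M HCl, THF, 0 °C → rt
Reagents that add atoms: water, O
Why: acid hydrolysis of the enol ether with vinylogous opening of the adjacent epoxide (C7–O cleavage, C6–O retained) gives the conjugated γ-hydroxy enal with C7=C8, and the same acid removes the primary silyl ether.

Step 16
Reactants: 22 methyl (2E)-5-[(1S,4R,4aR,8aS)-2-formyl-4-hydroxy-5,5,8a-trimethyl-1,4,4a,5,6,7,8,8a-octahydronaphthalen-1-yl]-3-(hydroxymethyl)pent-2-enoate
Product: 23 methyl (2E)-3-[(formyloxy)methyl]-5-[(1S,4R,4aR,8aS)-2-formyl-4-hydroxy-5,5,8a-trimethyl-1,4,4a,5,6,7,8,8a-octahydronaphthalen-1-yl]pent-2-enoate (target)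
Conditions: AcOCHO, pyridine, CH2Cl2, −40 °C
Reagents that add atoms: acetic formic anhydride, CC(=O)OC=O
Why: O-formylation with a mixed anhydride at low temperature should select the unhindered primary allylic alcohol over the secondary 6-OH, which is crowded by C5 and the C4 gem-dimethyl group.

**Compound list**

1 | 3-ethoxycyclohex-2-en-1-one | CCOC1=CC(=O)CCC1 | starting material
2 | 3-ethoxy-1-vinylcyclohex-2-en-1-ol | CCOC1=CC(O)(C=C)CCC1 | intermediate
3 | 3-vinylcyclohex-2-en-1-one | C=CC1=CC(=O)CCC1 | intermediate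
4 | bromomagnesium (S)-3-methyl-3-vinylcyclohex-1-en-1-olate | C1=C(O[Mg]Br)CCC[C@@]1(C)C=C | intermediate
5 | (S)-trimethyl[(3-methyl-3-vinylcyclohex-1-en-1-yl)oxy]silane | C1=C(O[Si](C)(C)C)CCC[C@@]1(C)C=C | intermediate
6 | (tert-butyldimethylsilyloxy)acetaldehyde | O=CCO[Si](C)(C)C(C)(C)C | starting material
7 | 1-(tert-butyldimethylsilyloxy)but-3-en-2-ol (racemic) | C=CC(O)CO[Si](C)(C)C(C)(C)C | intermediate
8 | 1-(tert-butyldimethylsilyloxy)but-3-en-2-one | C=CC(=O)CO[Si](C)(C)C(C)(C)C | intermediate
9 | (3S)-2-[4-(tert-butyldimethylsilyloxy)-3-oxobutyl]-3-methyl-3-vinylcyclohexan-1-one (C9 epimers) | CC(C)(C)[Si](C)(C)OCC(=O)CCC1C(=O)CCC[C@@]1(C)C=C | intermediate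
10 | methyl (2E)-3-[(tert-butyldimethylsilyloxy)methyl]-5-[(2S)-2-methyl-6-oxo-2-vinylcyclohexyl]pent-2-enoate (C9 epimers) | COC(=O)/C=C(\CCC1C(=O)CCC[C@@]1(C)C=C)CO[Si](C)(C)C(C)(C)C | intermediate
11 | methyl (2E)-3-[(tert-butyldimethylsilyloxy)methyl]-5-[(2S)-2-(2-hydroxyethyl)-2-methyl-6-oxocyclohexyl]pent-2-enoate (C9 epimers) | COC(=O)/C=C(\CCC1C(=O)CCC[C@@]1(C)CCO)CO[Si](C)(C)C(C)(C)C | intermediate
12 | bis(trimethylsilyl) derivative of 11 (C8=C7 enol silane and O-silyl ether) | COC(=O)/C=C(\CCC1C(O[Si](C)(C)C)=CCC[C@@]1(C)CCO[Si](C)(C)C)CO[Si](C)(C)C(C)(C)C | intermediate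
13 | methyl (2E)-3-[(tert-butyldimethylsilyloxy)methyl]-5-[(6S)-6-(2-hydroxyethyl)-6-methyl-2-oxocyclohex-3-en-1-yl]pent-2-enoate (C9 epimers) | COC(=O)/C=C(\CCC1C(=O)C=CC[C@@]1(C)CCO)CO[Si](C)(C)C(C)(C)C | intermediate
14 | methyl (2E)-3-[(tert-butyldimethylsilyloxy)methyl]-5-[(6S)-6-(2-iodoethyl)-6-methyl-2-oxocyclohex-3-en-1-yl]pent-2-enoate (C9 epimers) | COC(=O)/C=C(\CCC1C(=O)C=CC[C@@]1(C)CCI)CO[Si](C)(C)C(C)(C)C | intermediate
15 | methyl (2E)-3-[(tert-butyldimethylsilyloxy)methyl]-5-[(6R)-2-(tert-butyldimethylsilyloxy)-6-(2-iodoethyl)-6-methylcyclohexa-2,4-dien-1-yl]pent-2-enoate (C9 epimers) | COC(=O)/C=C(\CCC1C(O[Si](C)(C)C(C)(C)C)=CC=C[C@@]1(C)CCI)CO[Si](C)(C)C(C)(C)C | intermediate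
16 | 2-methylpropene (isobutylene) | CC(C)=C | starting material
17 | methyl (2E)-3-[(tert-butyldimethylsilyloxy)methyl]-5-[(8aR)-5,5,8a-trimethyl-2-oxo-1,2,4a,5,6,7,8,8a-octahydronaphthalen-1-yl]pent-2-enoate (C5 and C9 epimers) | COC(=O)/C=C(\CCC1C(=O)C=CC2C(C)(C)CCC[C@@]12C)CO[Si](C)(C)C(C)(C)C | intermediate
18 | methyl (2E)-3-[(tert-butyldimethylsilyloxy)methyl]-5-[(1S,4aR,8aR)-5,5,8a-trimethyl-2-oxo-1,2,4a,5,6,7,8,8a-octahydronaphthalen-1-yl]pent-2-enoate | COC(=O)/C=C(\CC[C@@H]1C(=O)C=C[C@@H]2C(C)(C)CCC[C@@]12C)CO[Si](C)(C)C(C)(C)C | intermediate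
19 | 6,7-epoxy-8-ketone from 18, epoxide on the H-5 face | COC(=O)/C=C(\CC[C@@H]1C(=O)[C@H]3O[C@H]3[C@@H]2C(C)(C)CCC[C@@]12C)CO[Si](C)(C)C(C)(C)C | intermediate
20 | C8 methoxymethylene enol ether of 19 (E/Z mixture at C8=C17) | COC(=O)/C=C(\CC[C@@H]1C(=COC)[C@H]3O[C@H]3[C@@H]2C(C)(C)CCC[C@@]12C)CO[Si](C)(C)C(C)(C)C | intermediate
21 | 16-O-TBS ether of 22 (6-hydroxy-7-en-17-al) | COC(=O)/C=C(\CC[C@@H]1C(C=O)=C[C@@H](O)[C@@H]2C(C)(C)CCC[C@@]12C)CO[Si](C)(C)C(C)(C)C | intermediate
22 | methyl (2E)-5-[(1S,4R,4aR,8aS)-2-formyl-4-hydroxy-5,5,8a-trimethyl-1,4,4a,5,6,7,8,8a-octahydronaphthalen-1-yl]-3-(hydroxymethyl)pent-2-enoate | COC(=O)/C=C(\CC[C@@H]1C(C=O)=C[C@@H](O)[C@@H]2C(C)(C)CCC[C@@]12C)CO | intermediate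
23 | methyl (2E)-3-[(formyloxy)methyl]-5-[(1S,4R,4aR,8aS)-2-formyl-4-hydroxy-5,5,8a-trimethyl-1,4,4a,5,6,7,8,8a-octahydronaphthalen-1-yl]pent-2-enoate | COC(=O)/C=C(\CC[C@@H]1C(C=O)=C[C@@H](O)[C@@H]2C(C)(C)CCC[C@@]12C)COC=O | target

**Step count and risks**

Total: 16 steps. Longest linear sequence: 14 steps (1 → 23 through steps 1, 2 and 5–16); steps 3 and 4 are a two-step branch to enone 8.

Step 11 (proposed new method). What may go wrong: addition of the unactivated primary radical to isobutylene may be too slow, so that hydrogen abstraction, attack on the substrate's own dienol ether at C7, or oligomerisation wins. The tertiary cation may also lose a proton instead of being captured, or the dienol ether may be desilylated before ring closure. The fallback uses known chemistry only, sets out from 11 and returns at 17. Appel iodination of 11 gives the saturated iodo ketone F1. Keck radical allylation with tributyl(2-methylallyl)stannane (AIBN, benzene, 80 °C) forms C2–C3 and gives the 4-methylpent-4-enyl ketone F2. Saegusa–Ito oxidation as in step 8 gives the enone F3. Markovnikov addition of HCl (CH2Cl2, −78 °C) gives the tertiary chloride F4. Soft enolisation as in step 10 gives the chloro dienol silyl ether F5. ZnCl2 in CH2Cl2 then ionises the tertiary chloride, and the dienol ether closes C4–C5 (Reetz-type tert-alkylation) to give 17.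

Step 12. What may go wrong: the equilibrium may not favour the trans-fused, C9-equatorial isomer strongly enough, equilibration at the hindered C5 may be slow, or the base may deconjugate the enone. The fallback sets C5 and C6 kinetically instead; it sets out from 17 and returns at 22. Transketalisation (2-ethyl-2-methyl-1,3-dioxolane, ethylene glycol, TsOH) moves the double bond to C5=C6 and gives the ketal F6, which erases C5. Hydroboration–oxidation (BH3·THF, then H2O2/NaOAc) adds H-5 and 6-OH syn on the face away from C20 and gives the alcohol F7. Silylation (t-BuMe2SiOTf, 2,6-lutidine) gives the silyl ether F8. Mild acid deketalisation followed by DBU, which places the C9 chain equatorial in the now trans-fused ketone, gives the ketone F9. KN(SiMe3)2/PhNTf2 enolises toward C7 and gives the vinyl triflate F10. Reductive carbonylation catalysed by zerovalent palladium (Pd(PPh3)4, CO, Bu3SnH) gives the bis-silylated enal F11. HF·pyridine removes both silyl groups to give 22.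

Step 10. What may go wrong: enolisation toward C9 instead of C5 would give the cross-conjugated dienol ether, and ring closure in step 11 would then take place at C9. The fallback sets out from 14 and returns at 17. Heating 14 with isopropenyl acetate and catalytic TsOH (thermodynamic conditions, which give through-conjugated dienol esters from cyclohexenones) gives the dienyl acetate F12. F12 is then used in place of 15 under the conditions of step 11, the acetyl group leaving in place of the silyl group, to give 17.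

Further compounds
F1 | step 11 | methyl (2E)-3-[(tert-butyldimethylsilyloxy)methyl]-5-[(2S)-2-(2-iodoethyl)-2-methyl-6-oxocyclohexyl]pent-2-enoate (C9 epimers) | COC(=O)/C=C(\CCC1C(=O)CCC[C@@]1(C)CCI)CO[Si](C)(C)C(C)(C)C
F2 | step 11 | methyl (2E)-3-[(tert-butyldimethylsilyloxy)methyl]-5-[2-methyl-2-(4-methylpent-4-en-1-yl)-6-oxocyclohexyl]pent-2-enoate (C10 as in 11; C9 epimers) | COC(=O)/C=C(\CCC1C(=O)CCC[C@@]1(C)CCCC(C)=C)CO[Si](C)(C)C(C)(C)C
F3 | step 11 | C6=C7 enone of F2 | COC(=O)/C=C(\CCC1C(=O)C=CC[C@@]1(C)CCCC(C)=C)CO[Si](C)(C)C(C)(C)C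
F4 | step 11 | tertiary chloride from F3 (4-chloro-4-methylpentyl arm) | COC(=O)/C=C(\CCC1C(=O)C=CC[C@@]1(C)CCCC(C)(C)Cl)CO[Si](C)(C)C(C)(C)C
F5 | step 11 | through-conjugated TBS dienol ether of F4 | COC(=O)/C=C(\CCC1C(O[Si](C)(C)C(C)(C)C)=CC=C[C@@]1(C)CCCC(C)(C)Cl)CO[Si](C)(C)C(C)(C)C
F6 | step 12 | C8 ethylene ketal with C5=C6 double bond (C9 epimers) | COC(=O)/C=C(\CCC1C3(OCCO3)CC=C2C(C)(C)CCC[C@@]12C)CO[Si](C)(C)C(C)(C)C
F7 | step 12 | 6-hydroxy C8 ketal, trans-fused, 6-OH on the H-5 face (C9 epimers) | COC(=O)/C=C(\CCC1C3(OCCO3)C[C@@H](O)[C@@H]2C(C)(C)CCC[C@@]12C)CO[Si](C)(C)C(C)(C)C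
F8 | step 12 | 6-O-TBS ether of F7 | COC(=O)/C=C(\CCC1C3(OCCO3)C[C@@H](O[Si](C)(C)C(C)(C)C)[C@@H]2C(C)(C)CCC[C@@]12C)CO[Si](C)(C)C(C)(C)C
F9 | step 12 | 6-O-TBS 8-ketone, C9 chain equatorial | COC(=O)/C=C(\CC[C@@H]1C(=O)C[C@@H](O[Si](C)(C)C(C)(C)C)[C@@H]2C(C)(C)CCC[C@@]12C)CO[Si](C)(C)C(C)(C)C
F10 | step 12 | C7=C8 vinyl triflate of F9 | COC(=O)/C=C(\CC[C@@H]1C(OS(=O)(=O)C(F)(F)F)=C[C@@H](O[Si](C)(C)C(C)(C)C)[C@@H]2C(C)(C)CCC[C@@]12C)CO[Si](C)(C)C(C)(C)C
F11 | step 12 | 6,16-bis-O-TBS ether of 22 | COC(=O)/C=C(\CC[C@@H]1C(C=O)=C[C@@H](O[Si](C)(C)C(C)(C)C)[C@@H]2C(C)(C)CCC[C@@]12C)CO[Si](C)(C)C(C)(C)C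
F12 | step 10 | through-conjugated dienyl acetate of 14 | COC(=O)/C=C(\CCC1C(OC(C)=O)=CC=C[C@@]1(C)CCI)CO[Si](C)(C)C(C)(C)C
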